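**Assumption:** the target is exactly the stereoisomer of the given SMILES; carbons are numbered C1 (lactone C=O) to C12 along the polypropionate chain, and β-keto lactones are drawn as their enol tautomers.

## Retrosynthetic overview

1. Target 21 ⇐ spiro-trione 19 by equatorial hydride delivery to the C9 ketone and in-situ acetylation.
2. 19 ⇐ 17 by forming C2–C7 in an intramolecular silyloxypyrylium Mukaiyama–Michael reaction; this closes the cyclohexanone and the 2-oxabicyclo[2.2.2]octane and creates the spiro centre (last rings formed).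
3. 17 ⇐ ketone 11 + trans-β-lactone 14 by a two-carbon ring expansion of the oxetanone (insertion of C7–C8 into its acyl–O bond) to the dihydropyranone.
4. 11 ⇐ cis-β-lactone 6 + ethyl propanoate by a two-carbon ring expansion of the oxetanone (insertion of C1–C2) to the β-keto-δ-lactone; 6 ⇐ aldehyde 3 + propanoyl chloride (C4–C5).
5. 3 ⇐ two propanal (D-proline aldol). Ring order: oxetanone → δ-lactone → dihydropyranone → carbocycle and bridged lactone.

## Route

Step 1
Reactants: 1 propanal (2 equiv)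
Product: 2 (2R,3R)-3-hydroxy-2-methylpentanal
Conditions: D-proline (10 mol %), DMF, 4 °C, slow addition of 1
Reagents that add atoms: none
Why: Proline-catalysed direct aldol dimerisation (enamine catalysis) gives the anti dimer, D-proline setting C2 (future C6) as R; the carbinol centre (major anti isomer drawn, minor syn isomer removed at 3) is irrelevant because it is oxidised in step 5.

Step 2
Reactants: 2 (2R,3R)-3-hydroxy-2-methylpentanal
Product: 3 (2R,3R)-2-methyl-3-(triethylsilyloxy)pentanal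
Conditions: TESCl, imidazole, CH2Cl2, 0 °C
Reagents that add atoms: chlorotriethylsilane CC[Si](Cl)(CC)CC
Why: Standard silylation of the aldol; TES is chosen so that the acidic work-up of step 4 removes it without a separate step.

Step 3
Reactants: 3 (2R,3R)-2-methyl-3-(triethylsilyloxy)pentanal; 4 propanoyl chloride
Product: 6 (3S,4R)-3-methyl-4-[(2S,3R)-3-(triethylsilyloxy)pentan-2-yl]oxetan-2-one, via methylketene 5 (not isolated)
Conditions: O-TMS-quinidine (10 mol %; the pseudoenantiomer gives the antipodal lactone series), LiClO4, i-Pr2NEt, CH2Cl2/Et2O, −78 °C, slow addition of 4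
Reagents that add atoms: none
Why: Cinchona/Li⁺-catalysed acyl halide–aldehyde cyclocondensation (ammonium-enolate aldol–lactonisation) gives the cis-β-lactone; catalyst control, reinforced by the anti-Felkin preference of Z-enolate-type additions to α-methyl aldehydes, sets C4 (S) and C5 (R), i.e. C4/C5 syn and C5/C6 anti.

Step 4
Reactants: 6 (3S,4R)-3-methyl-4-[(2S,3R)-3-(triethylsilyloxy)pentan-2-yl]oxetan-2-one; 7 ethyl propanoate
Product: 10 (5S,6R)-4-hydroxy-6-[(2R,3R)-3-hydroxypentan-2-yl]-3,5-dimethyl-5,6-dihydro-2H-pyran-2-one, via lithium enolate of ethyl propanoate 8 (not isolated), via open-chain δ-hydroxy-β-keto ester 9 (not isolated)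
Conditions: LDA, THF, −78 °C; add 6, −78 → 0 °C; 1 M NaOH (aq), 23 °C; then 3 M HCl to pH 1, 23 °C
Reagents that add atoms: none
Why: Claisen-type two-carbon ring expansion of the β-lactone: the ester enolate attacks the strained lactone carbonyl, and the released C5 alkoxide re-closes on the ethyl ester (translactonisation) to the enolised β-keto-δ-lactone; no stereocentre is touched and the acid also cleaves the TES ether.

Step 5
Reactants: 10 (5S,6R)-4-hydroxy-6-[(2R,3R)-3-hydroxypentan-2-yl]-3,5-dimethyl-5,6-dihydro-2H-pyran-2-one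
Product: 11 (5S,6S)-4-hydroxy-3,5-dimethyl-6-[(2S)-3-oxopentan-2-yl]-5,6-dihydro-2H-pyran-2-one
Conditions: Dess–Martin periodinane, CH2Cl2, 0 → 23 °C
Reagents that add atoms: none
Why: Dess–Martin oxidation of the secondary alcohol under non-basic conditions, so the α-stereocentre C6 and the β-acyloxy ketone (E1cB-prone) survive.

Step 6
Reactants: 12 (R)-4-methyloxetan-2-one
Product: 14 (3R,4R)-3,4-dimethyloxetan-2-one, via lithium enolate of the lactone 13 (not isolated)
Conditions: LDA, THF, −78 °C; MeI, −78 °C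
Reagents that add atoms: iodomethane CI
Why: β-Lactone enolate alkylation occurs anti to the C4 methyl and gives the trans lactone, which carries C11 (R) from the chiral pool and C10 (R) in the final anti relationship.

Step 7
Reactants: 11 (5S,6S)-4-hydroxy-3,5-dimethyl-6-[(2S)-3-oxopentan-2-yl]-5,6-dihydro-2H-pyran-2-one; 14 (3R,4R)-3,4-dimethyloxetan-2-one
Product: 17 (5S,6S)-4-hydroxy-3,5-dimethyl-6-{(1S)-1-[(2R,3R)-2,3,5-trimethyl-4-oxo-3,4-dihydro-2H-pyran-6-yl]ethyl}-5,6-dihydro-2H-pyran-2-one, via dilithium dianion of the keto lactone 15 (not isolated), via open-chain δ-hydroxy-β-diketone 16 (not isolated)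
Conditions: LiHMDS (3.1 equiv), THF, −78 °C; 14, −78 → −40 °C; AcOH; then TFA (cat.), CH2Cl2, 0 °C
Reagents that add atoms: none
Why: Second two-carbon ring expansion of a β-lactone: the kinetic C8 enolate (ethyl side; the lactone is shielded as its enolate) is C-acylated at the lactone carbonyl (Claisen acylation), and the freed C11 hydroxyl cyclodehydrates onto C7 to the 2,3-dihydro-4H-pyran-4-one; C10 and C11 come unchanged from 14 and the mild acid leaves C6 intact.

Step 8
Reactants: 17 (5S,6S)-4-hydroxy-3,5-dimethyl-6-{(1S)-1-[(2R,3R)-2,3,5-trimethyl-4-oxo-3,4-dihydro-2H-pyran-6-yl]ethyl}-5,6-dihydro-2H-pyran-2-one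
Product: 19 (1R,3'S,4S,5'R,6S,6'R,7S,8R)-3',4,5',6,6',7-hexamethylspiro[2-oxabicyclo[2.2.2]octane-8,2'-oxane]-3,4',5-trione, via C9 trimethylsilyl enol ether 18 (not isolated)
Conditions: TMSOTf (2.5 equiv), 2,6-lutidine (1.1 equiv), CH2Cl2, −78 → −20 °C; then 1 M HCl, THF, 0 °C
Reagents that add atoms: none
Why: Proposed new method: intramolecular silyloxypyrylium Mukaiyama–Michael spiroannulation, in which TMSOTf/lutidine turns the enolised β-keto lactone into its C2-nucleophilic silyl enol ether (blocking O-attack) and TMSOTf O-silylates the vinylogous ester to a 4-silyloxy-2,3-dihydropyrylium (oxocarbenium at C7); six-membered boat attack of C2 on C7 forges both quaternary centres, the C3 silyloxocarbenium returns TMS to triflate, and the C8=C9 silyl enol ether is protonated axially on work-up (C8 methyl equatorial); C2 is fixed by the C5 tether and C7 by A1,3 strain (C6–H rather than C6–Me eclipses the C8 methyl, so the ring oxygen ends syn to the lactone bridge); the closest known reaction type is the silyl-triflate-mediated conjugate addition of silyl enol ethers to chromones and 4-pyranones.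

Step 9
Reactants: 19 (1R,3'S,4S,5'R,6S,6'R,7S,8R)-3',4,5',6,6',7-hexamethylspiro[2-oxabicyclo[2.2.2]octane-8,2'-oxane]-3,4',5-trione
Product: 21 (1R,3'R,4S,4'R,5'R,6S,6'R,7S,8S)-3',4,5',6,6',7-hexamethyl-3,5-dioxospiro[2-oxabicyclo[2.2.2]octane-8,2'-oxan]-4'-yl acetate (CNP0257416.1), via lithium C9 alkoxide 20 (not isolated)
Conditions: L-Selectride (1.1 equiv), THF, −78 °C; then Ac2O, DMAP, −78 → 23 °C
Reagents that add atoms: acetic anhydride CC(=O)OC(C)=O
Why: Bulky-hydride ketone reduction with in-situ O-acylation: the axial face of the C9 ketone is blocked by the axial C6 branch on the spiro carbon, so hydride enters equatorially and gives the axial alkoxide (C9 R), which Ac2O traps; the C3 ketone (next to quaternary C2) and the lactone are too hindered or unreactive at −78 °C.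

## Compound list

1 | propanal | CCC=O | starting material
2 | (2R,3R)-3-hydroxy-2-methylpentanal | O=C[C@H](C)[C@H](O)CC | intermediate
3 | (2R,3R)-2-methyl-3-(triethylsilyloxy)pentanal | O=C[C@H](C)[C@H](O[Si](CC)(CC)CC)CC | intermediate
4 | propanoyl chloride | CCC(Cl)=O | starting material
5 | methylketene (prop-1-en-1-one) | CC=C=O | intermediate (not isolated)
6 | (3S,4R)-3-methyl-4-[(2S,3R)-3-(triethylsilyloxy)pentan-2-yl]oxetan-2-one | O=C1[C@@H](C)[C@H](O1)[C@H](C)[C@H](O[Si](CC)(CC)CC)CC | intermediate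
7 | ethyl propanoate | CCC(=O)OCC | starting material
8 | lithium enolate of ethyl propanoate | [Li+].CC=C([O-])OCC | intermediate (not isolated)
9 | ethyl (4S,5R,6S,7R)-5-hydroxy-2,4,6-trimethyl-3-oxo-7-(triethylsilyloxy)nonanoate (C2 epimers, formed as its lithium salt) | CCOC(=O)C(C)C(=O)[C@@H](C)[C@H](O)[C@H](C)[C@H](O[Si](CC)(CC)CC)CC | intermediate (not isolated)
10 | (5S,6R)-4-hydroxy-6-[(2R,3R)-3-hydroxypentan-2-yl]-3,5-dimethyl-5,6-dihydro-2H-pyran-2-one | CC1=C(O)[C@@H](C)[C@H](OC1=O)[C@H](C)[C@H](O)CC | intermediate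
11 | (5S,6S)-4-hydroxy-3,5-dimethyl-6-[(2S)-3-oxopentan-2-yl]-5,6-dihydro-2H-pyran-2-one | CC1=C(O)[C@@H](C)[C@H](OC1=O)[C@H](C)C(=O)CC | intermediate
12 | (R)-4-methyloxetan-2-one | C[C@@H]1CC(=O)O1 | starting material
13 | lithium enolate of (R)-4-methyloxetan-2-one | [Li+].C[C@@H]1C=C([O-])O1 | intermediate (not isolated)
14 | (3R,4R)-3,4-dimethyloxetan-2-one | O=C1[C@H](C)[C@@H](C)O1 | intermediate
15 | dilithium dianion of 11 (lactone enolate and C7=C8 ketone enolate) | [Li+].[Li+].CC1=C([O-])[C@@H](C)[C@H](OC1=O)[C@H](C)C([O-])=CC | intermediate (not isolated)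
16 | (5S,6S)-4-hydroxy-6-[(2S,6R,7R)-7-hydroxy-4,6-dimethyl-3,5-dioxooctan-2-yl]-3,5-dimethyl-5,6-dihydro-2H-pyran-2-one (C4' epimers/enol) | CC1=C(O)[C@@H](C)[C@H](OC1=O)[C@H](C)C(=O)C(C)C(=O)[C@H](C)[C@@H](C)O | intermediate (not isolated)
17 | (5S,6S)-4-hydroxy-3,5-dimethyl-6-{(1S)-1-[(2R,3R)-2,3,5-trimethyl-4-oxo-3,4-dihydro-2H-pyran-6-yl]ethyl}-5,6-dihydro-2H-pyran-2-one | CC1=C(O)[C@@H](C)[C@H](OC1=O)[C@H](C)C2=C(C)C(=O)[C@H](C)[C@@H](C)O2 | intermediate
18 | C9 (oxane C4') trimethylsilyl enol ether of 19, C8=C9 double bond | C[Si](C)(C)OC=1[C@H](C)[C@@H](C)O[C@@]2(C=1C)[C@@H](C)[C@H]1OC(=O)[C@]2(C)C(=O)[C@H]1C | intermediate (not isolated)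
19 | (1R,3'S,4S,5'R,6S,6'R,7S,8R)-3',4,5',6,6',7-hexamethylspiro[2-oxabicyclo[2.2.2]octane-8,2'-oxane]-3,4',5-trione | O=C1[C@H](C)[C@@H](C)O[C@@]2([C@@H]1C)[C@@H](C)[C@H]1OC(=O)[C@]2(C)C(=O)[C@H]1C | intermediate
20 | lithium alkoxide of the axial C9 (oxane C4') alcohol of 19 | [Li+].[O-][C@@H]1[C@H](C)[C@@H](C)O[C@@]2([C@@H]1C)[C@@H](C)[C@H]1OC(=O)[C@]2(C)C(=O)[C@H]1C | intermediate (not isolated)
21 | (1R,3'R,4S,4'R,5'R,6S,6'R,7S,8S)-3',4,5',6,6',7-hexamethyl-3,5-dioxospiro[2-oxabicyclo[2.2.2]octane-8,2'-oxan]-4'-yl acetate (CNP0257416.1) | CC(=O)O[C@@H]1[C@H](C)[C@@H](C)O[C@@]2([C@@H]1C)[C@@H](C)[C@H]1OC(=O)[C@]2(C)C(=O)[C@H]1C | target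

## Step count and risk

Total step count: 9. Longest linear sequence: 8 (steps 1, 2, 3, 4, 5, 7, 8, 9); step 6 is a one-step side branch.

The three steps most likely to fail:

**Step 8 (the proposed new spiroannulation).** The risks are O- instead of C-attack, loss of the C6 configuration through γ-deprotonation of the pyrylium, and a reversible or sluggish closure to two adjacent quaternary centres. The fallback uses known chemistry and sets out from 11. The trianion of 11 (LiHMDS, THF, −78 °C) is C-acylated with (E)-2-methylbut-2-enoyl chloride to give the open-chain tiglyl β-diketone (5S,6S)-6-[(2S,6E)-4,6-dimethyl-3,5-dioxooct-6-en-2-yl]-4-hydroxy-3,5-dimethyl-5,6-dihydro-2H-pyran-2-one F8. Mild base (Cs2CO3, MeCN, 23 °C) then drives reversible 6-endo oxa-Michael ring closure and intramolecular aldol/Michael C2–C7 bond formation (both textbook enolate reactions) under thermodynamic control. The fallback comes back to the route at 19, with the C8, C10 and C11 methyls settling equatorial; base exposure must be kept short because C4 is also enolisable.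

**Step 7 (trianion acylation and ring expansion to the dihydropyranone).** The risks are enolate attack at the alkyl instead of the acyl carbon of 14, poor behaviour of the polyanion, and retro-aldol of the adduct. The fallback is the classical aldol–oxidation–cyclodehydration construction of dihydropyranones and sets out from 11 and 14. Lactone 14 is opened with MeNHOMe·HCl/Me2AlCl to (2R,3R)-3-hydroxy-N-methoxy-N,2-dimethylbutanamide F3. Silylation (TESCl, imidazole) gives (2R,3R)-N-methoxy-N,2-dimethyl-3-(triethylsilyloxy)butanamide F4, and DIBAL-H reduction gives (2R,3R)-2-methyl-3-(triethylsilyloxy)butanal F5. A boron aldol of 11 (Cy2BCl, Et3N, 2.2 equiv, enolisation at C8) with F5 gives the C8–C9 aldol adduct F6 (C8/C9 epimer mixture, inconsequential). Dess–Martin oxidation gives the β-diketone silyl ether F7, and HF·pyridine removes the TES group and cyclodehydrates; the fallback comes back to the route at 17.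

**Step 4 (ester-enolate ring expansion of the α-branched β-lactone).** The risks are enolisation of 6 instead of addition and incomplete relactonisation. The fallback sets out from 6. Methanolysis (cat. NaOMe, MeOH, 0 °C) gives methyl (2S,3R,4S,5R)-3-hydroxy-2,4-dimethyl-5-(triethylsilyloxy)heptanoate F1. Acylation with propanoyl chloride 4 and pyridine gives methyl (2S,3R,4S,5R)-2,4-dimethyl-3-(propanoyloxy)-5-(triethylsilyloxy)heptanoate F2. A LiHMDS-mediated Dieckmann cyclisation (THF, −78 → 0 °C) followed by 3 M HCl (TES removal) comes back to the route at 10.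

Further compounds
F1 | step 4 | methyl (2S,3R,4S,5R)-3-hydroxy-2,4-dimethyl-5-(triethylsilyloxy)heptanoate | COC(=O)[C@@H](C)[C@H](O)[C@H](C)[C@H](O[Si](CC)(CC)CC)CC
F2 | step 4 | methyl (2S,3R,4S,5R)-2,4-dimethyl-3-(propanoyloxy)-5-(triethylsilyloxy)heptanoate | COC(=O)[C@@H](C)[C@H](OC(=O)CC)[C@H](C)[C@H](O[Si](CC)(CC)CC)CC
F3 | step 7 | (2R,3R)-3-hydroxy-N-methoxy-N,2-dimethylbutanamide | CON(C)C(=O)[C@H](C)[C@@H](C)O
F4 | step 7 | (2R,3R)-N-methoxy-N,2-dimethyl-3-(triethylsilyloxy)butanamide | CON(C)C(=O)[C@H](C)[C@@H](C)O[Si](CC)(CC)CC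
F5 | step 7 | (2R,3R)-2-methyl-3-(triethylsilyloxy)butanal | O=C[C@H](C)[C@@H](C)O[Si](CC)(CC)CC
F6 | step 7 | (5S,6S)-4-hydroxy-6-[(2S,6S,7R)-5-hydroxy-4,6-dimethyl-3-oxo-7-(triethylsilyloxy)octan-2-yl]-3,5-dimethyl-5,6-dihydro-2H-pyran-2-one (C4'/C5' epimer mixture) | CC1=C(O)[C@@H](C)[C@H](OC1=O)[C@H](C)C(=O)C(C)C(O)[C@H](C)[C@@H](C)O[Si](CC)(CC)CC
F7 | step 7 | (5S,6S)-6-[(2S,6R,7R)-4,6-dimethyl-3,5-dioxo-7-(triethylsilyloxy)octan-2-yl]-4-hydroxy-3,5-dimethyl-5,6-dihydro-2H-pyran-2-one | CC1=C(O)[C@@H](C)[C@H](OC1=O)[C@H](C)C(=O)C(C)C(=O)[C@H](C)[C@@H](C)O[Si](CC)(CC)CC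
F8 | step 8 | (5S,6S)-6-[(2S,6E)-4,6-dimethyl-3,5-dioxooct-6-en-2-yl]-4-hydroxy-3,5-dimethyl-5,6-dihydro-2H-pyran-2-one | CC1=C(O)[C@@H](C)[C@H](OC1=O)[C@H](C)C(=O)C(C)C(=O)/C(C)=C/C
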